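The data were computed for substances that don't exist; scatter was added.

5 questions stand before you: which flask gives most target, and how much target each flask holds at the end.

1. the flask that comes out highest in amount of target, in percent of the substrate charged, or "all alike" when all lie within 1.5 percentage points (oak / ash / maple / birch / all alike)
2. target at the end, in percent of the substrate charged, oak
3. target at the end, in percent of the substrate charged, ash
4. target at the end, in percent of the substrate charged, maple
5. target at the end, in percent of the substrate charged, birch

| flask | substrate | partner | protic impurity | remark | time |
|---|---|---|---|---|---|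
| alpha | 0.38 M | 1.1 equiv | 0.038 M | run made earlier |  |
| gamma | 0.38 M | 1.1 equiv | 0.076 M | run made earlier |  |
| oak | 0.38 M | 1.10 equiv | 0.0380 M | everything together at the start | 4.0 h |
| ash | 0.38 M (fed, over 2.5 h) | 1.10 equiv | 0.0380 M | all else is in the flask from the start; the feed brings no volume worth counting | 4.0 h |
| maple | 0.38 M | 1.10 equiv (fed, over 2.5 h) | 0.0380 M | all else is in the flask from the start; the feed brings no volume worth counting | 4.0 h |
| birch | 0.38 M | 1.10 equiv (in portions, 5, over 2.5 h) | 0.0380 M | first portion at the start, last at 2.5 h | 4.0 h |

- alpha (time / h: target / %): 0.333: 61.3; 0.500: 70.2; 0.667: 76.0; 1.00: 82.1; 1.50: 86.4; 2.50: 91.4; 4.00: 93.5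
- gamma (time / min: target / %): 3.00: 20.7; 6.00: 32.5; 10.0: 45.6; 15.0: 53.8; 20.0: 61.1; 25.0: 65.5

(standard deviation of a reading: 0.5 percentage points)



Draw the curve of the alpha run first, since oak repeats its recipe. It rises steeply, to 61.3% by 0.333 h, and at that same moment, 20.0 min, the gamma run, with twice the protic impurity, stands at 61.1%, so this pair of readings differs by less than the scatter of 0.5 percentage points. The knee comes near 1.00 h, at 82.1%, and after 2.50 h the curve gains 2.1 points more, up to 93.5%.

Where does it level? My own reckoning is that each protic impurity takes one partner, so you subtract the impurity from the partner charge and divide by the substrate charged; this usable-partner ceiling, the theoretical yield, comes to 100%. Oak, ash, maple and birch carry the same charges, so they share this one ceiling. Alpha still stands 6.5 points under it at its last reading, so I put oak near that reading and expect the fed flasks under the ceiling too.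

The forecast names oak as highest and gives oak 93.7%, ash 90.3%, maple 90.7% and birch 89.9%, and of the fed flasks it says: “Maple is marginally best of these, since some impurity survives”.

The flasks give oak as highest, with oak at 93.0%, ash at 89.5%, maple at 82.5% and birch at 82.7%, so the forecast stands 8.2 points too high for maple and 7.2 points too high for birch.

    partner + protic impurity → quenched reagent (k = 0.146 /M/min)
    substrate + partner → target, rate k2*[substrate]^1.5*[partner]^0.5 (k = 0.210 /M/min)
    2 substrate → self-condensation product (k = 0.00386 /M/min)

The path from 2 substrate to self-condensation product is the largest single effect between oak and maple: with that path taken away, their gap shrinks from 10 points to 2.5 points. You can read the same loss against the ceiling. Left for 40.0 h, oak reaches 96.6%, which is 3.4 points under the ceiling, and its self-condensation product holds 3.20% of the substrate charged. Maple, left as long, reaches 87.2%, which is 13 points under the ceiling, and its self-condensation product holds 12.7%.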